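**Plan**

Labels: oxolane O1, C2 (bears ring A, 3,4,5-trimethoxyphenyl), C3 (bears C6H2OH), C4 (bears C7H2–ring B, 3,4-dimethoxyphenyl), C5 (CH2).
Cuts, in retrosynthetic order: C4–C7 (as C4=C7, Wittig, back to a 4-oxo oxolane); O1–C5 (carbenoid O–H insertion, back to an acyclic hydroxy diazoketone); C5=N2 (diazo transfer onto a methyl ketone that stems from a vinyl group); C2–C3 (aldol).
Enabling feature: C5 is the one ring carbon without a substituent, so closing O1–C5 creates no stereocentre. The carbonyl that a diazoketone requires then falls on the neighbouring C4, where C7 and ring B must be attached, and it leaves C3 free to settle trans to ring A.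
Forward: but-3-enoic acid supplies C6, C3, C4 and C5 in one piece, the aldol adds C2 with ring A, the oxolane (the only new ring) closes in step 8, and ring B arrives in step 10.
Stereochemistry: C2 and C3 come from an auxiliary-controlled boron syn aldol. Reducing the imide carbonyl to C6 and oxidising the vinyl group to the C4 ketone swaps the roles of the two C3 branches, which turns the syn adduct into the anti (later 2,3-trans) series. C4 comes from hydrogenation on the face away from the C3 side chain.

Key step: step 8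

Remark: the benzylidene oxolane made in step 10 is expected as an E/Z mixture (Z, with ring B turned towards C5, probably dominant). Both isomers give the same product in step 11, so its SMILES carries no alkene descriptor.

**Route**

Step 1
Reactants: 1 but-3-enoic acid; 2 (R)-4-benzyl-1,3-oxazolidin-2-one
Product: 4 (R)-4-benzyl-3-(but-3-enoyl)-1,3-oxazolidin-2-one, via mixed pivalic anhydride 3 (not isolated)
Conditions: t-BuCOCl, Et3N, THF, −20 °C; then 2, LiCl, −20 °C → rt
Reagents that add atoms: none
Why: Mixed-anhydride N-acylation of an oxazolidinone under LiCl/Et3N activation is a standard entry to chiral imides, attack falls on the unhindered butenoyl carbonyl of 3, and any drift of the alkene into conjugation is harmless because the crotonoyl imide gives the same dienolate in step 2.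

Step 2
Reactants: 4 (R)-4-benzyl-3-(but-3-enoyl)-1,3-oxazolidin-2-one; 5 3,4,5-trimethoxybenzaldehyde
Product: 8 (R)-4-benzyl-3-{(2R)-2-[(R)-hydroxy(3,4,5-trimethoxyphenyl)methyl]but-3-enoyl}-1,3-oxazolidin-2-one, via dibutylboron (Z)-dienolate 6 (not isolated), via dibutylboron aldolate 7 (not isolated)
Conditions: Bu2BOTf, Et3N, CH2Cl2, −78 → 0 °C; 5, −78 → 0 °C; then H2O2, MeOH, pH 7 buffer, 0 °C
Reagents that add atoms: none
Why: Evans syn aldol, in which the (Z)-boron dienolate reacts at its α-carbon through a chair Zimmerman–Traxler transition state on the face away from the benzyl group of the (R)-auxiliary, which should set C2 as R and place vinyl and hydroxyl syn at C3/C2.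

Step 3
Reactants: 8 aldol adduct
Product: 9 (1R,2S)-2-ethenyl-1-(3,4,5-trimethoxyphenyl)propane-1,3-diol
Conditions: LiBH4, MeOH (1.1 equiv), THF, 0 °C
Reagents that add atoms: none
Why: Reductive cleavage of the exocyclic imide carbonyl with LiBH4/MeOH is the usual non-epimerising auxiliary removal, and because this carbon becomes C6 while the vinyl group is kept for C4–C5, the syn adduct now belongs to the anti series needed for a 2,3-trans oxolane.

Step 4
Reactants: 9 (1R,2S)-2-ethenyl-1-(3,4,5-trimethoxyphenyl)propane-1,3-diol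
Product: 11 (1R,2S)-1-(triethylsilyloxy)-2-[(triisopropylsilyloxy)methyl]-1-(3,4,5-trimethoxyphenyl)but-3-ene, via primary TIPS ether 10 (not isolated)
Conditions: TIPSCl (1.05 equiv), imidazole, DMF, 0 °C → rt; then TESCl, rt
Reagents that add atoms: chlorotriisopropylsilane CC(C)[Si](Cl)(C(C)C)C(C)C; chlorotriethylsilane CC[Si](Cl)(CC)CC
Why: Sterically differentiated silylation, in which bulky TIPSCl should take only the primary C6 hydroxyl and the smaller TESCl then caps the benzylic C2 hydroxyl with a group that can later be removed beside TIPS.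

Step 5
Reactants: 11 bis-silyl ether
Product: 12 (3S,4R)-4-(triethylsilyloxy)-3-[(triisopropylsilyloxy)methyl]-4-(3,4,5-trimethoxyphenyl)butan-2-one
Conditions: PdCl2 (10 mol %), Cu(OAc)2·H2O (20 mol %), O2 (1 atm), DMA–H2O 7:1, rt
Reagents that add atoms: water O
Why: Tsuji–Wacker oxidation, in which divalent palladium activates the monosubstituted alkene for Markovnikov attack of water at C4, as is routine for protected homoallylic alcohols, while the acetate-buffered copper co-oxidant keeps the medium mild enough for the TES ether.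

Step 6
Reactants: 12 methyl ketone
Product: 15 (3S,4R)-1-diazo-4-(triethylsilyloxy)-3-[(triisopropylsilyloxy)methyl]-4-(3,4,5-trimethoxyphenyl)butan-2-one, via kinetic lithium enolate 13 (not isolated), via trifluoroacetyl diketone 14 (not isolated)
Conditions: LiN(SiMe3)2, THF, −78 °C; CF3CO2CH2CF3, −78 °C; then MsN3, Et3N, H2O (1 equiv), MeCN, rt
Reagents that add atoms: methanesulfonyl azide CS(=O)(=O)N=[N+]=[N-]
Why: Detrifluoroacetylative diazo transfer (Regitz type), in which the amide base deprotonates the unhindered methyl group C5 under kinetic control rather than the tertiary C3–H, trifluoroacetylation activates C5, and the sulfonyl azide delivers N2 with loss of the trifluoroacetyl group, so no enolate arises at C3 next to its two β-silyloxy groups.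

Step 7
Reactants: 15 TES-protected diazoketone
Product: 16 (3S,4R)-1-diazo-4-hydroxy-3-[(triisopropylsilyloxy)methyl]-4-(3,4,5-trimethoxyphenyl)butan-2-one (anti)
Conditions: Bu4NF, AcOH (1:1), THF, 0 °C
Reagents that add atoms: none
Why: Selective fluoride desilylation, since the triethylsilyl ether is cleaved far faster than the hindered triisopropylsilyl ether, the diazoketone tolerates the near-neutral fluoride/acetate medium, and the buffer protonates the C2 alkoxide at once so that retro-aldol cleavage and silyl migration from O6 should not intervene.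

Step 8
Reactants: 16 (3S,4R)-1-diazo-4-hydroxy-3-[(triisopropylsilyloxy)methyl]-4-(3,4,5-trimethoxyphenyl)butan-2-one
Product: 17 (4S,5R)-5-(3,4,5-trimethoxyphenyl)-4-[(triisopropylsilyloxy)methyl]oxolan-3-one
Conditions: Rh2(OAc)4 (1 mol %), CH2Cl2 (0.01 M), rt, slow addition of 16
Reagents that add atoms: none
Why: Rh2(OAc)4, a dimer of divalent rhodium, binds the diazo carbon C5 at an axial site and expels N2 to leave an electrophilic carbenoid; a lone pair of the C2 hydroxyl adds to C5 to give a cyclic oxonium ylide, and a 1,2-proton shift with release of the catalyst completes the O1–C5 bond. This is the intramolecular carbenoid O–H insertion of hydroxy α-diazoketones, the established entry to oxolan-3-ones. The single ring closes in a 5-exo mode, because the Rh=C5 bond under attack lies outside the O1–C2–C3–C4–C5 array being formed. No stereocentre is created since C5 becomes CH2, C2 is untouched because only its O–H bond reacts, and C3, now α to the ketone, already sits in the more stable arrangement trans to ring A, so any enolisation corrects itself. The step needs chemoselectivity for O–H capture over Buchner addition to ring A (the substrate is a 1-diazo-4-arylbutan-2-one), over ylide formation at O6 (equally five atoms away), over Wolff rearrangement and over carbene dimerisation. The unhindered and more basic hydroxyl oxygen is the fastest trap, the three isopropyl groups shield O6, acetate ligands give a less electrophilic carbenoid than the perfluorocarboxylates that favour arene attack, and slow addition into dilute catalyst suppresses dimer formation.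

Step 9
Reactants: 18 4-(chloromethyl)-1,2-dimethoxybenzene
Product: 19 (3,4-dimethoxybenzyl)triphenylphosphonium chloride
Conditions: PPh3, toluene, reflux
Reagents that add atoms: triphenylphosphine c1ccc(cc1)P(c1ccccc1)c1ccccc1
Why: SN2 quaternisation of triphenylphosphine by an electron-rich benzylic chloride is the standard preparation of a Wittig salt.

Step 10
Reactants: 17 (4S,5R)-5-(3,4,5-trimethoxyphenyl)-4-[(triisopropylsilyloxy)methyl]oxolan-3-one; 19 (3,4-dimethoxybenzyl)triphenylphosphonium chloride
Product: 21 (2R,3S)-4-[(3,4-dimethoxyphenyl)methylidene]-3-[(triisopropylsilyloxy)methyl]-2-(3,4,5-trimethoxyphenyl)oxolane (E/Z mixture), via benzylidene phosphorane 20 (not isolated)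
Conditions: 19 (1.5 equiv), KN(SiMe3)2 (1.4 equiv), THF, 0 °C; then 17, −78 °C → rt
Reagents that add atoms: none
Why: Wittig olefination, in which the semi-stabilised ylide is a far weaker base than a ketone enolate and the inductively activated oxolan-3-one carbonyl is a good acceptor, so C4=C7 formation should outrun enolisation, and any epimerisation at C3 only returns the favoured trans isomer.

Step 11
Reactants: 21 benzylidene oxolane
Product: 22 (2R,3S,4S)-4-[(3,4-dimethoxyphenyl)methyl]-3-[(triisopropylsilyloxy)methyl]-2-(3,4,5-trimethoxyphenyl)oxolane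
Conditions: H2 (1 atm), 10% Pd/C, pyridine (0.5 equiv), EtOAc, rt
Reagents that add atoms: none
Why: Heterogeneous syn hydrogenation, in which the alkene should meet the metal surface with the face opposite the neighbouring TIPSOCH2 group on C3, placing H on that face and C7 cis to C6 (4S), while pyridine-moderated Pd/C reduces alkenes without hydrogenolysis of benzylic ethers such as C2–O1.

Step 12
Reactants: 22 TIPS ether
Product: 23 [(2R,3S,4S)-4-[(3,4-dimethoxyphenyl)methyl]-2-(3,4,5-trimethoxyphenyl)oxolan-3-yl]methanol (CNP0107562.1)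
Conditions: Bu4NF, THF, rt
Reagents that add atoms: none
Why: Fluoride cleavage of a primary TIPS ether is routine and touches no stereocentre.

**Compound list**

1 | but-3-enoic acid | C=CCC(=O)O | starting material
2 | (R)-4-benzyl-1,3-oxazolidin-2-one | O=C1N[C@H](Cc2ccccc2)CO1 | starting material
3 | but-3-enoic pivalic anhydride | C=CCC(=O)OC(=O)C(C)(C)C | intermediate
4 | (R)-4-benzyl-3-(but-3-enoyl)-1,3-oxazolidin-2-one | C=CCC(=O)N1C(=O)OC[C@H]1Cc1ccccc1 | intermediate
5 | 3,4,5-trimethoxybenzaldehyde | COc1cc(C=O)cc(OC)c1OC | starting material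
6 | dibutylboron (Z)-dienolate of 4 | C=C/C=C(\OB(CCCC)CCCC)N1C(=O)OC[C@H]1Cc1ccccc1 | intermediate
7 | dibutylboron aldolate of 8 | C=C[C@@H](C(=O)N1C(=O)OC[C@H]1Cc1ccccc1)[C@@H](OB(CCCC)CCCC)c1cc(OC)c(OC)c(OC)c1 | intermediate
8 | (R)-4-benzyl-3-{(2R)-2-[(R)-hydroxy(3,4,5-trimethoxyphenyl)methyl]but-3-enoyl}-1,3-oxazolidin-2-one | C=C[C@@H](C(=O)N1C(=O)OC[C@H]1Cc1ccccc1)[C@@H](O)c1cc(OC)c(OC)c(OC)c1 | intermediate
9 | (1R,2S)-2-ethenyl-1-(3,4,5-trimethoxyphenyl)propane-1,3-diol | C=C[C@@H](CO)[C@@H](O)c1cc(OC)c(OC)c(OC)c1 | intermediate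
10 | (1R,2S)-2-[(triisopropylsilyloxy)methyl]-1-(3,4,5-trimethoxyphenyl)but-3-en-1-ol | C=C[C@@H](CO[Si](C(C)C)(C(C)C)C(C)C)[C@@H](O)c1cc(OC)c(OC)c(OC)c1 | intermediate
11 | (1R,2S)-1-(triethylsilyloxy)-2-[(triisopropylsilyloxy)methyl]-1-(3,4,5-trimethoxyphenyl)but-3-ene | C=C[C@@H](CO[Si](C(C)C)(C(C)C)C(C)C)[C@@H](O[Si](CC)(CC)CC)c1cc(OC)c(OC)c(OC)c1 | intermediate
12 | (3S,4R)-4-(triethylsilyloxy)-3-[(triisopropylsilyloxy)methyl]-4-(3,4,5-trimethoxyphenyl)butan-2-one | CC(=O)[C@@H](CO[Si](C(C)C)(C(C)C)C(C)C)[C@@H](O[Si](CC)(CC)CC)c1cc(OC)c(OC)c(OC)c1 | intermediate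
13 | terminal lithium enolate of 12 | C=C(O[Li])[C@@H](CO[Si](C(C)C)(C(C)C)C(C)C)[C@@H](O[Si](CC)(CC)CC)c1cc(OC)c(OC)c(OC)c1 | intermediate
14 | (5S,6R)-1,1,1-trifluoro-6-(triethylsilyloxy)-5-[(triisopropylsilyloxy)methyl]-6-(3,4,5-trimethoxyphenyl)hexane-2,4-dione | O=C(CC(=O)C(F)(F)F)[C@@H](CO[Si](C(C)C)(C(C)C)C(C)C)[C@@H](O[Si](CC)(CC)CC)c1cc(OC)c(OC)c(OC)c1 | intermediate
15 | (3S,4R)-1-diazo-4-(triethylsilyloxy)-3-[(triisopropylsilyloxy)methyl]-4-(3,4,5-trimethoxyphenyl)butan-2-one | [N-]=[N+]=CC(=O)[C@@H](CO[Si](C(C)C)(C(C)C)C(C)C)[C@@H](O[Si](CC)(CC)CC)c1cc(OC)c(OC)c(OC)c1 | intermediate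
16 | (3S,4R)-1-diazo-4-hydroxy-3-[(triisopropylsilyloxy)methyl]-4-(3,4,5-trimethoxyphenyl)butan-2-one | [N-]=[N+]=CC(=O)[C@@H](CO[Si](C(C)C)(C(C)C)C(C)C)[C@@H](O)c1cc(OC)c(OC)c(OC)c1 | intermediate
17 | (4S,5R)-5-(3,4,5-trimethoxyphenyl)-4-[(triisopropylsilyloxy)methyl]oxolan-3-one | O=C1CO[C@@H](c2cc(OC)c(OC)c(OC)c2)[C@@H]1CO[Si](C(C)C)(C(C)C)C(C)C | intermediate
18 | 4-(chloromethyl)-1,2-dimethoxybenzene | COc1ccc(CCl)cc1OC | starting material
19 | (3,4-dimethoxybenzyl)triphenylphosphonium chloride | COc1ccc(C[P+](c2ccccc2)(c2ccccc2)c2ccccc2)cc1OC.[Cl-] | intermediate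
20 | (3,4-dimethoxybenzylidene)triphenylphosphorane | COc1ccc(C=P(c2ccccc2)(c2ccccc2)c2ccccc2)cc1OC | intermediate
21 | (2R,3S)-4-[(3,4-dimethoxyphenyl)methylidene]-3-[(triisopropylsilyloxy)methyl]-2-(3,4,5-trimethoxyphenyl)oxolane, E/Z mixture | COc1ccc(C=C2CO[C@@H](c3cc(OC)c(OC)c(OC)c3)[C@@H]2CO[Si](C(C)C)(C(C)C)C(C)C)cc1OC | intermediate
22 | (2R,3S,4S)-4-[(3,4-dimethoxyphenyl)methyl]-3-[(triisopropylsilyloxy)methyl]-2-(3,4,5-trimethoxyphenyl)oxolane | COc1ccc(C[C@@H]2CO[C@@H](c3cc(OC)c(OC)c(OC)c3)[C@@H]2CO[Si](C(C)C)(C(C)C)C(C)C)cc1OC | intermediate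
23 | [(2R,3S,4S)-4-[(3,4-dimethoxyphenyl)methyl]-2-(3,4,5-trimethoxyphenyl)oxolan-3-yl]methanol | COc1ccc(C[C@@H]2CO[C@@H](c3cc(OC)c(OC)c(OC)c3)[C@@H]2CO)cc1OC | target

**Step count**

Total step count: 12. Longest linear sequence: 11 (steps 1–8 and 10–12). Step 9 is a one-step side branch.

**Steps most likely to fail**

Step 10 (Wittig). Addition of the semi-stabilised ylide to the hindered ketone may be too slow. Enolisation would then take over, followed by β-elimination of silanolate from C6 or opening of the ring at C2–O1.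

The fallback forms the C7–ring B bond instead of C4=C7. It sets out from 17.
- Non-basic Petasis methylenation (Cp2TiMe2, toluene, 70 °C) should give the 4-methylidene oxolane F1.
- 9-BBN-H (THF, rt) should add from the face away from the C3 side chain to give the B-alkyl borane F2, with H on C4 trans and C7 cis to C6.
- B-alkyl Suzuki–Miyaura coupling with commercial 4-bromo-1,2-dimethoxybenzene (Pd(dppf)Cl2, K3PO4, DMF–H2O, 50 °C) rejoins the route at 22, so step 11 is bypassed as well.

Step 8 (carbenoid O–H insertion). Capture of the carbenoid by ring A (Buchner-type addition), by O6 or by a second diazo molecule may compete with the hydroxyl group.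

The fallback makes the same O1–C5 bond by displacement at sp3 carbon. It sets out from 12.
- Kinetic enolisation and silylation (LiN(SiMe3)2, Me3SiCl, THF, −78 °C) should give the terminal silyl enol ether F3.
- NBS (THF, −78 → 0 °C) should give the bromomethyl ketone F4.
- PPTS in MeOH at 0 °C should remove the TES group to give the hydroxy bromoketone F5.
- K2CO3 in acetone at 0 °C should close the ring by a 5-exo-tet Williamson reaction, which comes back to the route at 17.

Step 11 (hydrogenation). Three processes are of concern: poor facial discrimination at the exocyclic alkene, migration of the double bond into the ring on the metal with loss of the C3 configuration, and hydrogenolysis of the benzylic C2–O1 bond.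

The fallback sets C4 by hydrogen-atom transfer to a ring radical. It sets out from 17.
- 3,4-Dimethoxybenzylmagnesium chloride F6 (from 18, Mg, THF, 0 °C) is stirred with anhydrous CeCl3 at −78 °C and should add to the ketone without enolisation, giving the tertiary alcohol F7. Either C4 epimer serves.
- Methyl oxalyl chloride with DMAP in CH2Cl2 should give the tertiary methyl oxalate F8.
- Bu3SnH and AIBN in refluxing toluene (Barton–McCombie-type deoxygenation) generate the C4 radical. It should take hydrogen from the stannane on the face opposite the C3 side chain, which leaves C7 cis to C6 and rejoins the route at 22.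

**Further compounds**

F1 | step 10 | (2R,3S)-4-methylidene-3-[(triisopropylsilyloxy)methyl]-2-(3,4,5-trimethoxyphenyl)oxolane | C=C1CO[C@@H](c2cc(OC)c(OC)c(OC)c2)[C@@H]1CO[Si](C(C)C)(C(C)C)C(C)C
F2 | step 10 | 9-{[(3S,4S,5R)-4-[(triisopropylsilyloxy)methyl]-5-(3,4,5-trimethoxyphenyl)oxolan-3-yl]methyl}-9-borabicyclo[3.3.1]nonane | C1CC2CCCC(C1)B2C[C@@H]1CO[C@@H](c2cc(OC)c(OC)c(OC)c2)[C@@H]1CO[Si](C(C)C)(C(C)C)C(C)C
F3 | step 8 | (3S,4R)-4-(triethylsilyloxy)-3-[(triisopropylsilyloxy)methyl]-2-(trimethylsilyloxy)-4-(3,4,5-trimethoxyphenyl)but-1-ene | C=C(O[Si](C)(C)C)[C@@H](CO[Si](C(C)C)(C(C)C)C(C)C)[C@@H](O[Si](CC)(CC)CC)c1cc(OC)c(OC)c(OC)c1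
F4 | step 8 | (3S,4R)-1-bromo-4-(triethylsilyloxy)-3-[(triisopropylsilyloxy)methyl]-4-(3,4,5-trimethoxyphenyl)butan-2-one | BrCC(=O)[C@@H](CO[Si](C(C)C)(C(C)C)C(C)C)[C@@H](O[Si](CC)(CC)CC)c1cc(OC)c(OC)c(OC)c1
F5 | step 8 | (3S,4R)-1-bromo-4-hydroxy-3-[(triisopropylsilyloxy)methyl]-4-(3,4,5-trimethoxyphenyl)butan-2-one | BrCC(=O)[C@@H](CO[Si](C(C)C)(C(C)C)C(C)C)[C@@H](O)c1cc(OC)c(OC)c(OC)c1
F6 | step 11 | 3,4-dimethoxybenzylmagnesium chloride | COc1ccc(C[Mg]Cl)cc1OC
F7 | step 11 | (4S,5R)-3-[(3,4-dimethoxyphenyl)methyl]-4-[(triisopropylsilyloxy)methyl]-5-(3,4,5-trimethoxyphenyl)oxolan-3-ol, carbinol carbon undefined | COc1ccc(CC2(O)CO[C@@H](c3cc(OC)c(OC)c(OC)c3)[C@@H]2CO[Si](C(C)C)(C(C)C)C(C)C)cc1OC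
F8 | step 11 | methyl oxalate ester of F7 | COc1ccc(CC2(OC(=O)C(=O)OC)CO[C@@H](c3cc(OC)c(OC)c(OC)c3)[C@@H]2CO[Si](C(C)C)(C(C)C)C(C)C)cc1OC
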